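## Structural features

Quercetin 3,4'-bissulfate is a flat, achiral flavonol. Benzo ring A (C4a to C8a, oxygenated at C5 and C7) is fused through C4a and C8a to the 4-pyranone ring C (O1, C2, C3, C4), and the catechol ring B hangs on C2 through the single bond C2–C1'. Five oxygens sit on this C6–C3–C6 skeleton: the enolic O3 and the phenolic O5, O7, O3' and O4'. The target carries hydrogen sulfate esters on O3 and O4' and free hydroxyls on the other three, so O4' has to be told apart from its ortho neighbour O3', and O3 from every phenol. The target has no stereocentre, but a 2,3-dihydro precursor has two adjacent ones at C2 and C3; they are temporary and vanish when ring C is aromatised. The fragile parts are the two sulfate monoesters (acid-labile, the enol sulfate at O3 most of all, and robust only as salts), the electron-rich catechol and phloroglucinol rings, and, on the way, a benzylic aryl ether and an α-ketol that dislike acid and base. The real difficulty is therefore not the carbon skeleton but putting two sulfates on two of five hydroxyls and handling a doubly charged, hydrolytically labile product at the end. The key step uses two features of the dihydro level: O3 is then a secondary alcohol on sp3 C3 rather than one more acidic hydroxyl of a polyphenol, and the bond C4–C4a can be made by acylating ring A, whose two carbons ortho to O1 are equivalent and carry three oxygen donors.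

## Logic of the disconnections

18 back to 16: the three O–CH2Ph bonds at O5, O7 and O3' are cut, together with the sodium/proton exchange at the sulfates (through 17). Benzyl is the permanent group because neutral hydrogenolysis is one of the few deprotections a sulfate monoester salt tolerates. The gain is that the polar, labile polyphenol appears only in the last operation. The forward step must spare the S–O bonds and the C2–C3 double bond and must release the free acid cold and briefly.

16 back to 14: the O3–S and O4'–S bonds are cut. Both sulfates go on in one operation and as late as possible, since nothing after them may be acidic. The gain is a neutral, chromatographable diol. The demand is that exactly O3 and O4' are free in 14 and that the chelated O3–H is driven to full conversion (through 15).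

14 back to 13: the O4'–allyl bond is cut. O4' needs a mask that is orthogonal to benzyl yet survives alkoxide, hydroxide, TFAA and an oxidation; allyl does, and zerovalent palladium removes it without touching benzyl ethers. The demand on the route is that no electrophilic halogen is used while the allyl double bond is present.

13 back to 11: the C2–C3 double bond is exchanged for two C–H bonds, so ring C goes to the dihydro level. This is what makes O3 an ordinary alcohol and lets ring C be closed by acylation. Both stereocentres are erased in the forward oxidation (through 12), so the configuration of 11 and of everything before it does not matter for the target, and diastereomer mixtures converge. The forward step must oxidise the C3 carbinol in the presence of an allyl ether, which rules out the usual iodine reagents for dihydroflavonols.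

11 back to 8: the bond C4–C4a is cut. Ring C opens to an acyclic acid in which ring A is a symmetric 3,5-dioxygenated aryl ether, so the site of acylation within ring A needs no control. The erythro (2R*,3R*) acid maps onto the trans (2R*,3R*) chromanone with both centres untouched. The C3 hydroxyl of 8 is left free, because the acylating reagent masks it in the flask (through 9 and 10). The demand is acylation of ring A and not of ring B (whose C6' could close an indanone), and no ionisation of the benzylic C2–O1 bond.

8 back to 5 and 6: the ether bond O1–C2 is cut and the acid is taken back to its methyl ester (through 7). Opening an epoxide at its benzylic carbon places the hydroxyl on the neighbouring carbon automatically, so O3 never has to be introduced by oxidation. The gain is two fragments of similar size, one of them purchasable. The demand is attack by phenoxide oxygen, not carbon, at the benzylic carbon and not at the carbon next to the ester.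

5 back to 3 and 4: the C2–C3 carbon–carbon bond and the O3–C3 bond are cut (Darzens retron). The aldehyde oxygen of 3 becomes O3 of the target. The gain is an aromatic aldehyde and a two-carbon ester. The demand is a glycidate that is handled without acid.

3 back to 2 and 1: the O3'–benzyl and then the O4'–allyl bonds are cut. The order follows acidity: the hydroxyl para to the formyl group is alkylated first under weak base, which fixes allyl on the future O4' and benzyl on the future O3'.

## Other disconnections considered

Alternative 1: The cut goes through C1'–C2 and C2–C3, so that C2 comes from carbon monoxide A4. Forward, the ring B aryl iodide A2, A4 and the enolate of the ring A α-alkoxy ketone A3 would be joined under Pd catalysis (carbonylative α-arylation) to the 2-alkoxy-1,3-diketone A1, drawn as its chelated enol. Acid would then remove the three methoxymethyl groups and close ring C at oxygen by cyclodehydration, which would lead straight to 14.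
- In its favour: the whole C6–C3–C6 chain is assembled in one convergent step, O3 is already on the ketone carbon, ring C forms at its final oxidation level, and no stereocentre ever appears. On redox economy (no oxidation step) and on the single deprotection that also closes the ring it is better than the chosen plan; in convergence the two are equal.
- Against it here: the α-alkoxy enolate of the di-ortho-substituted ketone A3 can be acylated at oxygen as well as at carbon. The product is more acidic than A3 and consumes base. Direct, non-carbonylative arylation competes when carbonylation is slow. A toxic gas or a two-chamber surrogate is needed.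
- Comparison: A3 needs three different oxygen masks and an ω-oxygen on a phloroacetophenone, and A2 a catechol with differentiated oxygens, so the step count to 14 comes out about equal, not lower. The chosen plan depends on substrate symmetry and ionic reactivity, the alternative on ligand-controlled chemoselectivity at palladium. The chosen plan is preferred because its selectivity is built into the substrate, at the price of one oxidation step.

Alternative 2: Ring A rather than ring C is dismantled: C5–C6, C7–C8 and C4a–C5 are cut, and ring C is taken ready-made from kojic acid A8. Forward, the pyranonyl diazo ketone A6 would undergo Wolff rearrangement to a vinylketene, which adds the siloxyalkyne A7 in a [2+2] sense. 4π opening of the cyclobutenone gives a dienylketene, whose 6π electrocyclisation onto the pyranone double bond and tautomerisation build aromatic ring A (Danheiser benzannulation) and give A5.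
- In its favour: ring C is at the final oxidation level with O3 supplied by the 5-hydroxyl of A8, and the annulation regiochemistry follows from the polarity of the ynol ether. Ring A emerges with O5 free and chelated and O7 silylated, so it is differentiated without any protecting-group step. On this last point and on redox economy it is better than the chosen plan.
- Against it: A6 needs a long linear preparation from A8 (O-protection, arylation of a pyranone C–H with ring B, oxidation of the hydroxymethyl group, diazo ketone formation). A diazo compound and ketene chemistry must be handled on scale. The electrocyclisation has to engage the double bond of a cross-conjugated 4-pyranone, for which precedent is thinner than for simple vinyl or aryl ketenes. Four kinds of protecting group remain around the sulfation, with the free 5-OH as a bystander.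
- Comparison: the chosen plan is clearly shorter and uses cheaper, safer reagents. Mechanistically the alternative is a four-stage pericyclic cascade against a single electrophilic substitution, elegant but harder to troubleshoot.

Alternative 3: The cut removes C4: C4a–C4, C4–C3 and O1–C2 are broken, with A4 as the carbonyl carbon. Forward, the o-iodophenol A10, A4 and the ring B alkyne A11 would combine under Pd catalysis (carbonylative Sonogashira coupling, then 6-endo-dig addition of the phenol oxygen to the ynone) to close pyranone ring C and give the flavone A9.
- In its favour: it is the most convergent plan, both partners are two or three steps from simple materials (A10 from 6, A11 from an aldehyde such as 3), this type of flavone annulation is well precedented, and no stereocentre is formed. In convergence and in steps to the flavone skeleton it is better than the chosen plan.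
- Against it here: A9 has hydrogen at C3, so the very oxygen that must carry one of the two sulfates is missing. It would have to be introduced late by oxidation of C3–H (metalation and oxidation, or epoxidation of the C2–C3 double bond and opening) on an electron-rich polyether. Mono-iodination of 6 must go ortho to the hydroxyl and not para, 5-exo closure to an aurone competes with the 6-endo mode, and A4 must be handled.
- Comparison: after C3 hydroxylation and acetal cleavage this route would also reach 14, so the last two steps are shared and the overall count is about equal. The chosen plan is preferred because O3 is present from the Darzens step onward; the alternative is its equal in leaving no lasting stereochemistry and better in convergence.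

Key step: step 5

Assumption: the target is taken as the free bis(hydrogen sulfate) exactly as drawn; since aryl and enol hydrogen sulfates are robust only as salts, the sulfates are carried as sodium salts and the acid form is released cold at the very end.
Remark: 5 and 7 to 12 are racemic; their SMILES show one enantiomer only to fix the relative configuration.

## Route

Step 1
Reactants: 1 3,4-dihydroxybenzaldehyde
Product: 2 4-(allyloxy)-3-hydroxybenzaldehyde
Conditions: allyl bromide (1.05 equiv), NaHCO3 (1.5 equiv), NaI (0.2 equiv), DMF, 40 °C
Reagents that add atoms: allyl bromide, C=CCBr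
Why: Williamson etherification under weak-base control: only the 4-OH, conjugated with the para formyl group and so the more acidic, is ionised by NaHCO3, so allylation should occur at O4 (the future O4'); NaI forms the more reactive allyl iodide in situ.

Step 2
Reactants: 2 4-(allyloxy)-3-hydroxybenzaldehyde
Product: 3 4-(allyloxy)-3-(benzyloxy)benzaldehyde
Conditions: BnBr (1.2 equiv), K2CO3 (1.5 equiv), DMF, 50 °C
Reagents that add atoms: benzyl bromide, BrCc1ccccc1
Why: Williamson benzylation of the remaining phenol (the future O3'); the temperature is far below that of an aromatic Claisen rearrangement of the allyl ether.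

Step 3
Reactants: 3 4-(allyloxy)-3-(benzyloxy)benzaldehyde; 4 methyl chloroacetate
Product: 5 methyl trans-3-[4-(allyloxy)-3-(benzyloxy)phenyl]oxirane-2-carboxylate (racemic)
Conditions: NaOMe (1.5 equiv), MeOH–THF, −10 °C to rt; neutral work-up, crystallisation or Et3N-deactivated silica
Reagents that add atoms: none
Why: Darzens glycidic ester condensation: the chloroacetate enolate adds to the aldehyde and the aldolate closes the epoxide by intramolecular SN2 displacement of chloride, so the aldehyde oxygen becomes the future O3. The trans isomer should predominate because the aldol step is reversible and the anti aldolate cyclises faster; some cis isomer is tolerable since both centres are erased in step 6.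

Step 4
Reactants: 5 methyl trans-3-[4-(allyloxy)-3-(benzyloxy)phenyl]oxirane-2-carboxylate; 6 3,5-bis(benzyloxy)phenol
Product: 8 erythro-3-[4-(allyloxy)-3-(benzyloxy)phenyl]-3-[3,5-bis(benzyloxy)phenoxy]-2-hydroxypropanoic acid (racemic), via methyl ester 7 (not isolated)
Conditions: 6 (1.2 equiv), Cs2CO3 (0.3 equiv), DMF, 60 °C; then LiOH·H2O (3 equiv), THF–H2O, 0 °C to rt; 1 M HCl to pH 3, 0 °C
Reagents that add atoms: lithium hydroxide monohydrate, [Li+].[OH-].O
Why: Base-catalysed SN2 opening of the aryl glycidate by the phenoxide of 6 at the benzylic carbon (the future C2), which the electron-rich aryl group activates, with inversion, so the trans epoxide gives the erythro (2R*,3R*) ether 7; in DMF the phenoxide should react at oxygen. Saponification in the same pot gives 8, which is freed from neutral material by acid–base extraction; the configuration is provisional because both centres are erased in step 6.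

Step 5
Reactants: 8 erythro-3-[4-(allyloxy)-3-(benzyloxy)phenyl]-3-[3,5-bis(benzyloxy)phenoxy]-2-hydroxypropanoic acid
Product: 11 trans-2-[4-(allyloxy)-3-(benzyloxy)phenyl]-5,7-bis(benzyloxy)-3-hydroxychroman-4-one (racemic), via mixed trifluoroacetic anhydride 9 (not isolated), via 3-O-trifluoroacetyl dihydroflavonol 10 (not isolated)
Conditions: TFAA (4 equiv), CH2Cl2 (0.02 M), 0 °C to rt; evaporate; NaHCO3, MeOH, 0 °C
Reagents that add atoms: none
Why: Excess TFAA first trifluoroacetylates the C3 hydroxyl and turns the carboxyl group into the mixed trifluoroacetic anhydride 9, which, helped by the TFA set free, acylates the ring A carbon ortho to O1 in an intramolecular Friedel–Crafts acylation; loss of trifluoroacetate and rearomatisation give 10, and methanolysis of this activated α-acyloxy ketone ester on work-up gives 11. The closest known reaction type is the TFAA-mediated cyclisation of 3-aryloxypropanoic acids to chroman-4-ones. Ring C is closed as a six-membered ring by 6-exo-trig attack of the arene carbon on the acyl carbon (bond C4–C4a), with the leaving group outside the ring. No stereocentre is created: C2 and C3 are carried over from 8, and since both are erased in step 6 even partial epimerisation at C3 next to the new ketone is harmless. Within ring A no site control is needed, because the two carbons ortho to O1 are related by the local symmetry of the 3,5-bis(benzyloxy)phenoxy group and the para carbon cannot reach. The selectivity that does need an argument is ring A against ring B, whose C6' (para to the 3'-benzyloxy group) could close a five-membered indanone: the ring A carbon has three oxygen donors (two ortho, one para) against one para donor at C6', and the six-membered mode is the faster one, so chromanone formation should win by a wide margin. Ionisation of the benzylic C2–O1 bond is held back because C2 is flanked by the trifluoroacetoxy-bearing C3 and the acyl group, and no Lewis acid is present, so the benzyl and allyl ethers should survive.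

Step 6
Reactants: 11 trans-2-[4-(allyloxy)-3-(benzyloxy)phenyl]-5,7-bis(benzyloxy)-3-hydroxychroman-4-one
Product: 13 2-[4-(allyloxy)-3-(benzyloxy)phenyl]-5,7-bis(benzyloxy)-3-hydroxy-4H-chromen-4-one, via chromane-3,4-dione 12 (not isolated)
Conditions: (COCl)2 (1.3 equiv), DMSO (2.6 equiv), CH2Cl2, −78 °C; then Et3N (5 equiv), −78 to 0 °C; cold aqueous quench
Reagents that add atoms: none
Why: Swern oxidation of an α-hydroxy ketone: the C3 carbinol is oxidised to the 3,4-dione 12, whose acidic C2–H enolises under Et3N to the aromatic 4-pyranone, so both stereocentres vanish. Activated DMSO is chosen over iodine-based dehydrogenation because it leaves the allyl double bond and the benzyl ethers untouched; only a small excess of activator and a cold quench are used so that the enolic product is not methylthiomethylated.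

Step 7
Reactants: 13 2-[4-(allyloxy)-3-(benzyloxy)phenyl]-5,7-bis(benzyloxy)-3-hydroxy-4H-chromen-4-one
Product: 14 5,7-bis(benzyloxy)-2-[3-(benzyloxy)-4-hydroxyphenyl]-3-hydroxy-4H-chromen-4-one
Conditions: Pd(PPh3)4 (5 mol %), morpholine (10 equiv), THF, rt
Reagents that add atoms: none
Why: Tsuji–Trost-type deallylation: zerovalent palladium ionises the allyl aryl ether to a π-allyl complex and the phenoxide, and morpholine traps the allyl unit irreversibly; benzyl ethers and the flavonol are inert under these neutral conditions.

Step 8
Reactants: 14 5,7-bis(benzyloxy)-2-[3-(benzyloxy)-4-hydroxyphenyl]-3-hydroxy-4H-chromen-4-one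
Product: 16 disodium 5,7-bis(benzyloxy)-2-[3-(benzyloxy)-4-(sulfonatooxy)phenyl]-4-oxo-4H-chromen-3-yl sulfate, via bis(pyridinium) salt 15 (not isolated)
Conditions: SO3·pyridine (10 equiv), pyridine, 50 °C; then aq. NaHCO3 to pH 8; C18, H2O–MeOH
Reagents that add atoms: sulfur trioxide pyridine complex, O=S(=O)([O-])[n+]1ccccc1; sodium hydrogen carbonate, [Na+].OC([O-])=O
Why: O-sulfation of a phenol and an enol with an amine–SO3 complex; O5, O7 and O3' are blocked as benzyl ethers, so only O3 and O4' can react, and excess reagent with gentle heating drives the chelated, hindered 3-OH to completion. Exchange to sodium gives a stable, isolable bis-sulfate salt.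

Step 9
Reactants: 16 disodium 5,7-bis(benzyloxy)-2-[3-(benzyloxy)-4-(sulfonatooxy)phenyl]-4-oxo-4H-chromen-3-yl sulfate
Product: 18 quercetin 3,4'-bissulfate (free acid form), via disodium salt 17 (not isolated)
Conditions: H2 (1 atm), 10% Pd/C, MeOH–THF–H2O, rt; filter; 1 M HCl (2.0 equiv), 0 °C; C18 cartridge (cold H2O, then MeOH); lyophilise
Reagents that add atoms: none
Why: Catalytic hydrogenolysis cleaves the three benzyl ethers, while sulfate monoester salts and the C2–C3 double bond of the 4-pyranone are not reduced under these conditions. The free acid is released only at the end, cold and with exactly two equivalents of HCl, because aryl and enol hydrogen sulfates hydrolyse under their own acidity.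

## Compound list

1 | 3,4-dihydroxybenzaldehyde | O=Cc1ccc(O)c(O)c1 | starting material
2 | 4-(allyloxy)-3-hydroxybenzaldehyde | O=Cc1ccc(OCC=C)c(O)c1 | intermediate
3 | 4-(allyloxy)-3-(benzyloxy)benzaldehyde | O=Cc1ccc(OCC=C)c(OCc2ccccc2)c1 | intermediate
4 | methyl chloroacetate | COC(=O)CCl | starting material
5 | methyl trans-3-[4-(allyloxy)-3-(benzyloxy)phenyl]oxirane-2-carboxylate, racemic (2R*,3S*) | COC(=O)[C@@H]1O[C@H]1c2ccc(OCC=C)c(OCc3ccccc3)c2 | intermediate
6 | 3,5-bis(benzyloxy)phenol | Oc1cc(OCc2ccccc2)cc(OCc2ccccc2)c1 | starting material
7 | methyl erythro-3-[4-(allyloxy)-3-(benzyloxy)phenyl]-3-[3,5-bis(benzyloxy)phenoxy]-2-hydroxypropanoate, racemic (2R*,3R*), not isolated | COC(=O)[C@H](O)[C@H](Oc1cc(OCc2ccccc2)cc(OCc2ccccc2)c1)c1ccc(OCC=C)c(OCc2ccccc2)c1 | intermediate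
8 | erythro-3-[4-(allyloxy)-3-(benzyloxy)phenyl]-3-[3,5-bis(benzyloxy)phenoxy]-2-hydroxypropanoic acid, racemic (2R*,3R*) | OC(=O)[C@H](O)[C@H](Oc1cc(OCc2ccccc2)cc(OCc2ccccc2)c1)c1ccc(OCC=C)c(OCc2ccccc2)c1 | intermediate
9 | erythro-3-[4-(allyloxy)-3-(benzyloxy)phenyl]-3-[3,5-bis(benzyloxy)phenoxy]-2-(trifluoroacetoxy)propanoic trifluoroacetic anhydride, racemic, not isolated | O=C(OC(=O)C(F)(F)F)[C@H](OC(=O)C(F)(F)F)[C@H](Oc1cc(OCc2ccccc2)cc(OCc2ccccc2)c1)c1ccc(OCC=C)c(OCc2ccccc2)c1 | intermediate
10 | trans-2-[4-(allyloxy)-3-(benzyloxy)phenyl]-5,7-bis(benzyloxy)-4-oxochroman-3-yl trifluoroacetate, racemic, not isolated | O=C1c2c(OCc3ccccc3)cc(OCc3ccccc3)cc2O[C@H](c2ccc(OCC=C)c(OCc3ccccc3)c2)[C@H]1OC(=O)C(F)(F)F | intermediate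
11 | trans-2-[4-(allyloxy)-3-(benzyloxy)phenyl]-5,7-bis(benzyloxy)-3-hydroxychroman-4-one, racemic (2R*,3R*) | O=C1c2c(OCc3ccccc3)cc(OCc3ccccc3)cc2O[C@H](c2ccc(OCC=C)c(OCc3ccccc3)c2)[C@H]1O | intermediate
12 | 2-[4-(allyloxy)-3-(benzyloxy)phenyl]-5,7-bis(benzyloxy)chromane-3,4-dione, racemic, not isolated | O=C1c2c(OCc3ccccc3)cc(OCc3ccccc3)cc2O[C@H](c2ccc(OCC=C)c(OCc3ccccc3)c2)C1=O | intermediate
13 | 2-[4-(allyloxy)-3-(benzyloxy)phenyl]-5,7-bis(benzyloxy)-3-hydroxy-4H-chromen-4-one (4'-O-allyl-3',5,7-tri-O-benzylquercetin) | O=c1c(O)c(-c2ccc(OCC=C)c(OCc3ccccc3)c2)oc2cc(OCc3ccccc3)cc(OCc3ccccc3)c12 | intermediate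
14 | 5,7-bis(benzyloxy)-2-[3-(benzyloxy)-4-hydroxyphenyl]-3-hydroxy-4H-chromen-4-one (3',5,7-tri-O-benzylquercetin) | O=c1c(O)c(-c2ccc(O)c(OCc3ccccc3)c2)oc2cc(OCc3ccccc3)cc(OCc3ccccc3)c12 | intermediate
15 | bis(pyridinium) 5,7-bis(benzyloxy)-2-[3-(benzyloxy)-4-(sulfonatooxy)phenyl]-4-oxo-4H-chromen-3-yl sulfate, not isolated | c1cc[nH+]cc1.c1cc[nH+]cc1.O=c1c(OS(=O)(=O)[O-])c(-c2ccc(OS(=O)(=O)[O-])c(OCc3ccccc3)c2)oc2cc(OCc3ccccc3)cc(OCc3ccccc3)c12 | intermediate
16 | disodium 5,7-bis(benzyloxy)-2-[3-(benzyloxy)-4-(sulfonatooxy)phenyl]-4-oxo-4H-chromen-3-yl sulfate | [Na+].[Na+].O=c1c(OS(=O)(=O)[O-])c(-c2ccc(OS(=O)(=O)[O-])c(OCc3ccccc3)c2)oc2cc(OCc3ccccc3)cc(OCc3ccccc3)c12 | intermediate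
17 | disodium 5,7-dihydroxy-2-[3-hydroxy-4-(sulfonatooxy)phenyl]-4-oxo-4H-chromen-3-yl sulfate, not isolated | [Na+].[Na+].O=c1c(OS(=O)(=O)[O-])c(-c2ccc(OS(=O)(=O)[O-])c(O)c2)oc2cc(O)cc(O)c12 | intermediate
18 | quercetin 3,4'-bissulfate, 5,7-dihydroxy-2-[3-hydroxy-4-(sulfooxy)phenyl]-4-oxo-4H-chromen-3-yl hydrogen sulfate | O=c1c(OS(=O)(=O)O)c(-c2ccc(OS(=O)(=O)O)c(O)c2)oc2cc(O)cc(O)c12 | target

## Step count and least certain steps

Total step count: 9. Longest linear sequence: 9 steps, from 1 to 18; 4 enters at step 3 and 6 at step 4.

**Step 5 (key step).**
- Most likely to go wrong: acid-induced ionisation of the benzylic C2–O1 ether (a p-alkoxybenzyl aryl ether) in the TFA that builds up, ending in loss of the ring A phenol or C-alkylation of ring A. Slow acylation is also possible, because the α-trifluoroacetoxy group weakens the mixed anhydride as an electrophile. Closure onto ring B is less likely.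
- Fallback: starting from 8, the hydroxyl is acetylated (Ac2O, pyridine, aqueous work-up) to the erythro 2-acetoxy acid F1. Oxalyl chloride with catalytic DMF converts it into the acid chloride F2. F2 is cyclised with SnCl4 in CH2Cl2 at −78 °C to the 3-O-acetyl dihydroflavonol F3, and mild methanolysis (catalytic K2CO3, MeOH, 0 °C) comes back to the route at 11. This replaces a protic mixed-anhydride medium by an isolable acyl chloride, an aprotic Lewis acid and low temperature, with O3 held as a stable ester.

**Step 4.**
- Most likely to go wrong: attack of the phenoxide at the ester carbonyl or at the carbon next to it instead of the benzylic carbon, reaction of the ambident phenoxide at carbon, or thermal rearrangement of the electron-rich glycidate before it is opened.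
- Fallback: starting from 5, the ester is saponified first (KOH, 1.0 equiv, cold EtOH) to the crystalline potassium trans-glycidate F4, which is never acidified. F4 is opened with the potassium phenoxide of 6 (6, KOH, H2O–DMSO, 60–80 °C). The carboxylate offers no electrophilic carbonyl and repels attack at the adjacent carbon, so the benzylic carbon should be the only site, as in known openings of glycidate salts by nitrogen and oxygen nucleophiles. Cold acidification comes back to the route at 8.

**Step 6.**
- Most likely to go wrong: further reaction of the enolic flavonol with activated sulfoxide (methylthiomethylation at O3 or C2), or incomplete tautomerisation of the dione.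
- Fallback: starting from 11, the order is reversed. Deallylation (Pd(PPh3)4, morpholine, THF) gives the 4'-hydroxy dihydroflavonol F5. With no alkene left, the classical dehydrogenation of dihydroflavonols (I2, KOAc, AcOH, reflux) can be used, and it comes back to the route at 14. The step count is unchanged.

**Step 8.**
- Most likely to go wrong: incomplete sulfation of the chelated, hindered 3-OH, leaving mixtures of mono- and bis-sulfate salts that are hard to separate.
- Fallback: starting from 14, both hydroxyls are sulfated with 2,2,2-trichloroethyl chlorosulfate (Et3N, DMAP, THF) to the neutral bis(2,2,2-trichloroethyl) sulfate diester F6, which can be purified on silica. Transfer hydrogenolysis (Pd/C, HCO2NH4, MeOH) then removes the trichloroethyl groups and the benzyl ethers in one operation to give the diammonium salt F7, and cold acidification as in step 9 comes back to the route at 18. This replaces steps 8 and 9.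

**Step 9.**
- Most likely to go wrong: hydrolytic loss of the enol 3-O-sulfate while the strongly acidic free form is handled in water and concentrated, or slow hydrogenolysis of the anionic substrate.
- Fallback: starting from 16, the acid is released before deprotection. Partition between cold dilute HCl and ethyl acetate–n-butanol puts the lipophilic benzylated bis(hydrogen sulfate) F8 into the organic layer. Hydrogenolysis of F8 in dry THF–EtOAc (H2, Pd/C) then needs only filtration and evaporation and comes back to the route at 18, so the deprotected product never meets aqueous acid.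

## Further compounds

F1 | step 5 | erythro-2-acetoxy-3-[4-(allyloxy)-3-(benzyloxy)phenyl]-3-[3,5-bis(benzyloxy)phenoxy]propanoic acid, racemic | OC(=O)[C@H](OC(C)=O)[C@H](Oc1cc(OCc2ccccc2)cc(OCc2ccccc2)c1)c1ccc(OCC=C)c(OCc2ccccc2)c1
F2 | step 5 | erythro-2-acetoxy-3-[4-(allyloxy)-3-(benzyloxy)phenyl]-3-[3,5-bis(benzyloxy)phenoxy]propanoyl chloride, racemic | ClC(=O)[C@H](OC(C)=O)[C@H](Oc1cc(OCc2ccccc2)cc(OCc2ccccc2)c1)c1ccc(OCC=C)c(OCc2ccccc2)c1
F3 | step 5 | trans-2-[4-(allyloxy)-3-(benzyloxy)phenyl]-5,7-bis(benzyloxy)-4-oxochroman-3-yl acetate, racemic | O=C1c2c(OCc3ccccc3)cc(OCc3ccccc3)cc2O[C@H](c2ccc(OCC=C)c(OCc3ccccc3)c2)[C@H]1OC(C)=O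
F4 | step 4 | potassium trans-3-[4-(allyloxy)-3-(benzyloxy)phenyl]oxirane-2-carboxylate, racemic | [K+].[O-]C(=O)[C@@H]1O[C@H]1c2ccc(OCC=C)c(OCc3ccccc3)c2
F5 | step 6 | trans-5,7-bis(benzyloxy)-2-[3-(benzyloxy)-4-hydroxyphenyl]-3-hydroxychroman-4-one, racemic | O=C1c2c(OCc3ccccc3)cc(OCc3ccccc3)cc2O[C@H](c2ccc(O)c(OCc3ccccc3)c2)[C@H]1O
F6 | step 8 | 5,7-bis(benzyloxy)-2-{3-(benzyloxy)-4-[(2,2,2-trichloroethoxy)sulfonyloxy]phenyl}-4-oxo-4H-chromen-3-yl 2,2,2-trichloroethyl sulfate | O=c1c(OS(=O)(=O)OCC(Cl)(Cl)Cl)c(-c2ccc(OS(=O)(=O)OCC(Cl)(Cl)Cl)c(OCc3ccccc3)c2)oc2cc(OCc3ccccc3)cc(OCc3ccccc3)c12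
F7 | step 8 | diammonium 5,7-dihydroxy-2-[3-hydroxy-4-(sulfonatooxy)phenyl]-4-oxo-4H-chromen-3-yl sulfate | [NH4+].[NH4+].O=c1c(OS(=O)(=O)[O-])c(-c2ccc(OS(=O)(=O)[O-])c(O)c2)oc2cc(O)cc(O)c12
F8 | step 9 | 5,7-bis(benzyloxy)-2-[3-(benzyloxy)-4-(sulfooxy)phenyl]-4-oxo-4H-chromen-3-yl hydrogen sulfate | O=c1c(OS(=O)(=O)O)c(-c2ccc(OS(=O)(=O)O)c(OCc3ccccc3)c2)oc2cc(OCc3ccccc3)cc(OCc3ccccc3)c12
A1 | alternative 1 | 1-[2,4-bis(benzyloxy)-6-(methoxymethoxy)phenyl]-3-[3-(benzyloxy)-4-(methoxymethoxy)phenyl]-2-(methoxymethoxy)propane-1,3-dione, chelated enol form | O/C(c1ccc(OCOC)c(OCc2ccccc2)c1)=C(\C(=O)c1c(OCOC)cc(OCc2ccccc2)cc1OCc1ccccc1)OCOC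
A2 | alternative 1 | 2-(benzyloxy)-4-iodo-1-(methoxymethoxy)benzene | COCOc1ccc(I)cc1OCc1ccccc1
A3 | alternative 1 | 1-[2,4-bis(benzyloxy)-6-(methoxymethoxy)phenyl]-2-(methoxymethoxy)ethan-1-one | COCOCC(=O)c1c(OCOC)cc(OCc2ccccc2)cc1OCc1ccccc1
A4 | alternative 1 | carbon monoxide | [C-]#[O+]
A5 | alternative 2 | 2-[3-(benzyloxy)-4-(methoxymethoxy)phenyl]-5-hydroxy-3-(methoxymethoxy)-7-(triisopropylsilyloxy)-4H-chromen-4-one | O=c1c(OCOC)c(-c2ccc(OCOC)c(OCc3ccccc3)c2)oc2cc(O[Si](C(C)C)(C(C)C)C(C)C)cc(O)c12
A6 | alternative 2 | 2-diazo-1-{6-[3-(benzyloxy)-4-(methoxymethoxy)phenyl]-5-(methoxymethoxy)-4-oxo-4H-pyran-2-yl}ethan-1-one | [N-]=[N+]=CC(=O)c1cc(=O)c(OCOC)c(-c2ccc(OCOC)c(OCc3ccccc3)c2)o1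
A7 | alternative 2 | (ethynyloxy)tri(propan-2-yl)silane | C#CO[Si](C(C)C)(C(C)C)C(C)C
A8 | alternative 2 | kojic acid, 5-hydroxy-2-(hydroxymethyl)-4H-pyran-4-one | O=c1cc(CO)occ1O
A9 | alternative 3 | 5,7-bis(benzyloxy)-2-[3-(benzyloxy)-4-(methoxymethoxy)phenyl]-4H-chromen-4-one | O=c1cc(-c2ccc(OCOC)c(OCc3ccccc3)c2)oc2cc(OCc3ccccc3)cc(OCc3ccccc3)c12
A10 | alternative 3 | 3,5-bis(benzyloxy)-2-iodophenol | Oc1cc(OCc2ccccc2)cc(OCc2ccccc2)c1I
A11 | alternative 3 | 2-(benzyloxy)-4-ethynyl-1-(methoxymethoxy)benzene | C#Cc1ccc(OCOC)c(OCc2ccccc2)c1
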